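**Plan** (azulene numbering of the target; ring A = cyclopentane C1, C2, C3, C3a, C8a; ring B = seven-membered ring C3a, C4 to C8, C8a)
1. Retrosynthesis: cut the cinnamate C–O bond, then the two methyl–carbinol bonds (C5 ester), then the C8–CH3 bond (enol triflate of a C8 ketone), then both ring-B bonds C4–C5 and C7–C8 at once in a (4+3) cycloaddition.
2. Enabling feature: ring B holds the three-carbon unit C5–C6(O)–C7 with oxygen on its middle carbon (a siloxyvinyl-carbene pattern). Both its ends are bonded to the four-carbon unit C4–C3a–C8a–C8, whose inner atoms are the ring-A fusion atoms, i.e. an s-cis-locked bis-exocyclic diene on a cyclopentane.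
3. Forward: ring A first (2-methylcyclopentenone → enol triflate → ester → vinylogous silyl ketene acetal), then ring B by rhodium-carbenoid cyclopropanation/Cope rearrangement. The diene carries C8 at the carboxyl level as a helper, so the adduct is a C8 enone; conjugate reduction, enolate triflation and methylation then move the ring-fusion alkene to C8=C8a. The C6 enol silane is the second helper.
4. Stereochemistry: C3 from a copper-catalysed asymmetric conjugate addition; C3a from hydride delivery anti to the C3 methyl; C5 and C6 (trans) from a ruthenium–BINAP hydrogenation with dynamic kinetic resolution; the E-alkene comes with the acid.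
5. End game: C5 ester → tertiary carbinol (MeMgBr), selective acylation of the secondary hydroxyl, removal of the phenol acetate.

Key step: step 6

Remark: the sense of induction in steps 1 and 10 is assigned by analogy with the parent cyclic substrates; the antipodal ligand would be used if it proved opposite.

**Step 1**
Reactants: 1 2-methylcyclopent-2-en-1-one
Product: 3 (3S)-2,3-dimethylcyclopent-1-en-1-yl trifluoromethanesulfonate, via aluminium enolate 2 (not isolated)
Conditions: Me3Al, Cu(O2CC4H3S) (copper thiophene-2-carboxylate, cat.), BINOL/bis(1-phenylethyl)amine phosphoramidite (enantiomer giving 3S), Et2O, −30 °C; then MeLi, THF, −78 °C; PhNTf2, −78 → 0 °C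
Reagents that add atoms: trimethylaluminium, C[Al](C)C; N-phenylbis(trifluoromethanesulfonimide), O=S(=O)(N(c1ccccc1)S(=O)(=O)C(F)(F)F)C(F)(F)F
Why: Copper-catalysed asymmetric conjugate addition sets the 3S centre under ligand control, and the regiodefined aluminium enolate, activated as its ate complex with MeLi, is O-triflated so that the enol double bond lies between the former carbonyl carbon and the methyl-bearing carbon (conjugate addition/enolate trapping).

**Step 2**
Reactants: 3 (3S)-2,3-dimethylcyclopent-1-en-1-yl trifluoromethanesulfonate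
Product: 4 methyl (3S)-2,3-dimethylcyclopent-1-ene-1-carboxylate
Conditions: Pd(OAc)2 (cat.), dppp, CO (1 atm), MeOH, Et3N, DMF, 60 °C
Reagents that add atoms: carbon monoxide, [C-]#[O+]; methanol, CO
Why: Palladium-catalysed alkoxycarbonylation of an enol triflate (oxidative addition, CO insertion, methanolysis) is routine for hindered cyclic triflates and leaves the remote stereocentre untouched.

**Step 3**
Reactants: 4 methyl (3S)-2,3-dimethylcyclopent-1-ene-1-carboxylate
Product: 6 tert-butyl{methoxy[(3S)-3-methyl-2-methylidenecyclopentylidene]methoxy}dimethylsilane, via lithium dienolate 5 (not isolated)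
Conditions: LiN(iPr)2, THF/DMPU, −78 °C; then t-BuMe2SiCl, −78 → 0 °C
Reagents that add atoms: tert-butyldimethylsilyl chloride, CC(C)(C)[Si](C)(C)Cl
Why: Kinetic γ-deprotonation of the enoate at the methyl group cis to the ester (the tertiary γ-hydrogen at the stereocentre should be slower to leave) gives the cross-conjugated dienolate, which silylates on oxygen to the vinylogous silyl ketene acetal; the geometry about the ketene-acetal double bond is of no consequence.

**Step 4**
Reactants: 7 methyl acetoacetate
Product: 8 methyl 2-diazo-3-oxobutanoate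
Conditions: 4-acetamidobenzenesulfonyl azide, Et3N, MeCN, 0 °C → rt
Reagents that add atoms: 4-acetamidobenzenesulfonyl azide, CC(=O)Nc1ccc(cc1)S(=O)(=O)N=[N+]=[N-]
Why: Regitz diazo transfer to the doubly activated methylene of a β-keto ester.

**Step 5**
Reactants: 8 methyl 2-diazo-3-oxobutanoate
Product: 9 methyl 2-diazo-3-[(triisopropylsilyl)oxy]but-3-enoate
Conditions: iPr3SiOTf, Et3N, CH2Cl2, 0 °C
Reagents that add atoms: triisopropylsilyl trifluoromethanesulfonate, CC(C)[Si](OS(=O)(=O)C(F)(F)F)(C(C)C)C(C)C
Why: Soft enolisation and O-silylation of the acetyl group gives the siloxyvinyldiazoacetate, the bulky triisopropylsilyl group being chosen so that the derived enol silane survives steps 6 to 8.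

**Step 6**
Reactants: 6 tert-butyl{methoxy[(3S)-3-methyl-2-methylidenecyclopentylidene]methoxy}dimethylsilane; 9 methyl 2-diazo-3-[(triisopropylsilyl)oxy]but-3-enoate
Product: 12 methyl (3S)-3-methyl-8-oxo-6-[(triisopropylsilyl)oxy]-1,2,3,4,7,8-hexahydroazulene-5-carboxylate, via divinylcyclopropane 10 (not isolated), via ketal adduct 11 (not isolated)
Conditions: Rh2(O2CC7H15)4 (1 mol %), hexanes, 60 °C, slow addition of 9; then AcOH, THF/H2O, 0 °C
Reagents that add atoms: none
Why: Rh2(O2CC7H15)4 converts 9 into an electrophilic siloxyvinyl carbenoid whose carbene carbon attacks the unsubstituted methylene terminus of the ketene-acetal-activated diene 6 and cyclopropanates that exocyclic alkene to 10; a [3,3]-sigmatropic (Cope) rearrangement through a boat transition state then joins the vinyl CH2 to the ketene-acetal carbon, so C4–C5 and C7–C8 are made in one operation (a ring-opened zwitterion, should it intervene, is expected to collapse to the same adduct because the cation is localised on the dioxygenated carbon). The closest known reaction type is the rhodium-carbenoid tandem cyclopropanation/Cope rearrangement ((4+3) cycloaddition) of vinyldiazoacetates with dienes, including 1-methoxy-1-silyloxybutadiene. Ring B is closed as a seven-membered ring by sigmatropic ring expansion of the three-membered ring (formal (4+3) cycloaddition), not by an ionic cyclisation; ring A is untouched. No stereocentre that survives is created: the carbene carbon ends sp2 in the enol silane, and the ketal carbon C8 of 11 loses methanol and silanol on the aqueous acetic acid work-up to give the C8 ketone, so only the existing 3S centre is carried through. The step needs regio- and chemoselectivity (carbene carbon to the CH2 terminus, seven-membered ring and not a cyclopentene or a stalled cyclopropane); these should be secured by the donor bias of the ketene acetal, by the fixed s-cis geometry of the bis-exocyclic diene on ring A, and by the siloxy group of 9, which suppresses vinylogous attack at the vinyl terminus of the carbenoid.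

**Step 7**
Reactants: 12 methyl (3S)-3-methyl-8-oxo-6-[(triisopropylsilyl)oxy]-1,2,3,4,7,8-hexahydroazulene-5-carboxylate
Product: 14 methyl (3S,3aS)-3-methyl-6-[(triisopropylsilyl)oxy]-8-{[(trifluoromethyl)sulfonyl]oxy}-1,2,3,3a,4,7-hexahydroazulene-5-carboxylate, via silyl enol ether 13 (not isolated)
Conditions: [(Ph3P)CuH]6 (cat.), PhMe2SiH, toluene, rt; then CsF, PhNTf2, DME, rt
Reagents that add atoms: N-phenylbis(trifluoromethanesulfonimide), O=S(=O)(N(c1ccccc1)S(=O)(=O)C(F)(F)F)C(F)(F)F
Why: Copper-hydride-catalysed 1,4-hydrosilylation should deliver hydride to C3a of the tetrasubstituted enone from the face opposite the adjacent C3 methyl (setting 3aS) and give the regiodefined silyl enol ether, whose unhindered silyl group is cleaved by fluoride in preference to the triisopropylsilyl enol ether and trapped by PhNTf2 as the C8=C8a enol triflate (conjugate reduction with regiospecific enolate capture).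

**Step 8**
Reactants: 14 methyl (3S,3aS)-3-methyl-6-[(triisopropylsilyl)oxy]-8-{[(trifluoromethyl)sulfonyl]oxy}-1,2,3,3a,4,7-hexahydroazulene-5-carboxylate
Product: 15 methyl (3S,3aS)-3,8-dimethyl-6-[(triisopropylsilyl)oxy]-1,2,3,3a,4,7-hexahydroazulene-5-carboxylate
Conditions: MeZnCl, Pd(PPh3)4 (cat.), THF, 50 °C
Reagents that add atoms: methylzinc chloride, C[Zn]Cl
Why: Negishi cross-coupling of the enol triflate installs the C8 methyl on the pre-positioned tetrasubstituted alkene and tolerates the ester and the enol silane.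

**Step 9**
Reactants: 15 methyl (3S,3aS)-3,8-dimethyl-6-[(triisopropylsilyl)oxy]-1,2,3,3a,4,7-hexahydroazulene-5-carboxylate
Product: 16 methyl (3S,3aS)-3,8-dimethyl-6-oxo-1,2,3,3a,4,5,6,7-octahydroazulene-5-carboxylate (C5 epimers and enol form)
Conditions: Bu4NF, AcOH, THF, 0 °C
Reagents that add atoms: none
Why: Buffered fluoride desilylation frees the β-keto ester without the basic conditions that could move the β,γ-alkene into conjugation with the ketone.

**Step 10**
Reactants: 16 methyl (3S,3aS)-3,8-dimethyl-6-oxo-1,2,3,3a,4,5,6,7-octahydroazulene-5-carboxylate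
Product: 17 methyl (3S,3aS,5S,6S)-6-hydroxy-3,8-dimethyl-1,2,3,3a,4,5,6,7-octahydroazulene-5-carboxylate
Conditions: [RuCl(C6H6)((S)-BINAP)]Cl (cat.), H2 (100 atm), CH2Cl2, 50 °C
Reagents that add atoms: none
Why: Noyori hydrogenation with dynamic kinetic resolution: C5 epimerises rapidly through the enol while the (S)-BINAP–ruthenium hydride reduces one form, which should give the trans (5S,6S) hydroxy ester under catalyst control (an arrangement the ring is also expected to favour), the tetrasubstituted alkene being inert.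

**Step 11**
Reactants: 17 methyl (3S,3aS,5S,6S)-6-hydroxy-3,8-dimethyl-1,2,3,3a,4,5,6,7-octahydroazulene-5-carboxylate
Product: 19 (3S,3aS,5S,6S)-5-(2-hydroxypropan-2-yl)-3,8-dimethyl-1,2,3,3a,4,5,6,7-octahydroazulen-6-ol, via methyl ketone 18 (not isolated)
Conditions: MeMgBr (excess), THF, 0 °C → rt; aq. NH4Cl
Reagents that add atoms: methylmagnesium bromide, C[Mg]Br
Why: Double Grignard addition to the ester builds the tertiary carbinol, and the α-centre is not at risk because it already has the thermodynamically preferred trans arrangement.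

**Step 12**
Reactants: 19 (3S,3aS,5S,6S)-5-(2-hydroxypropan-2-yl)-3,8-dimethyl-1,2,3,3a,4,5,6,7-octahydroazulen-6-ol; 20 (2E)-3-(4-acetoxyphenyl)prop-2-enoic acid
Product: 21 (3S,3aS,5S,6S)-5-(2-hydroxypropan-2-yl)-3,8-dimethyl-1,2,3,3a,4,5,6,7-octahydroazulen-6-yl (2E)-3-(4-acetoxyphenyl)prop-2-enoate
Conditions: DCC, DMAP (cat.), CH2Cl2, 0 °C → rt
Reagents that add atoms: none
Why: Steglich esterification should acylate only the secondary hydroxyl, the tertiary carbinol being unreactive under carbodiimide/DMAP conditions, and keeps the E-alkene of the acid.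

**Step 13**
Reactants: 21 (3S,3aS,5S,6S)-5-(2-hydroxypropan-2-yl)-3,8-dimethyl-1,2,3,3a,4,5,6,7-octahydroazulen-6-yl (2E)-3-(4-acetoxyphenyl)prop-2-enoate
Product: 22 (3S,3aS,5S,6S)-5-(2-hydroxypropan-2-yl)-3,8-dimethyl-1,2,3,3a,4,5,6,7-octahydroazulen-6-yl (2E)-3-(4-hydroxyphenyl)prop-2-enoate
Conditions: K2CO3 (cat.), MeOH, 0 °C
Reagents that add atoms: none
Why: Base-catalysed methanolysis should remove the aryl acetate far faster than it attacks the hindered secondary cinnamate (selective transesterification of a phenyl ester).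

**Compound list**
1 | 2-methylcyclopent-2-en-1-one | CC1=CCCC1=O | starting material
2 | dimethylaluminium (3S)-2,3-dimethylcyclopent-1-en-1-olate | C[C@H]1CCC(O[Al](C)C)=C1C | intermediate
3 | (3S)-2,3-dimethylcyclopent-1-en-1-yl trifluoromethanesulfonate | C[C@H]1CCC(OS(=O)(=O)C(F)(F)F)=C1C | intermediate
4 | methyl (3S)-2,3-dimethylcyclopent-1-ene-1-carboxylate | COC(=O)C1=C(C)[C@@H](C)CC1 | intermediate
5 | lithium methoxy[(3S)-3-methyl-2-methylidenecyclopentylidene]methanolate | [Li+].[O-]C(OC)=C1CC[C@H](C)C1=C | intermediate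
6 | tert-butyl{methoxy[(3S)-3-methyl-2-methylidenecyclopentylidene]methoxy}dimethylsilane (either geometry at the ketene acetal) | COC(O[Si](C)(C)C(C)(C)C)=C1CC[C@H](C)C1=C | intermediate
7 | methyl acetoacetate | CC(=O)CC(=O)OC | starting material
8 | methyl 2-diazo-3-oxobutanoate | CC(=O)C(=[N+]=[N-])C(=O)OC | intermediate
9 | methyl 2-diazo-3-[(triisopropylsilyl)oxy]but-3-enoate | C=C(O[Si](C(C)C)(C(C)C)C(C)C)C(=[N+]=[N-])C(=O)OC | intermediate
10 | methyl 4-{[tert-butyl(dimethyl)silyl]oxy(methoxy)methylidene}-7-methyl-1-{1-[(triisopropylsilyl)oxy]ethenyl}spiro[2.4]heptane-1-carboxylate (7S; cyclopropane centres as formed) | C=C(O[Si](C(C)C)(C(C)C)C(C)C)C1(C(=O)OC)CC12[C@@H](C)CCC2=C(OC)O[Si](C)(C)C(C)(C)C | intermediate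
11 | methyl (3S)-8-[(tert-butyldimethylsilyl)oxy]-8-methoxy-3-methyl-6-[(triisopropylsilyl)oxy]-1,2,3,4,7,8-hexahydroazulene-5-carboxylate (C8 epimers) | COC1(O[Si](C)(C)C(C)(C)C)CC(O[Si](C(C)C)(C(C)C)C(C)C)=C(C(=O)OC)CC2=C1CC[C@@H]2C | intermediate
12 | methyl (3S)-3-methyl-8-oxo-6-[(triisopropylsilyl)oxy]-1,2,3,4,7,8-hexahydroazulene-5-carboxylate | O=C1CC(O[Si](C(C)C)(C(C)C)C(C)C)=C(C(=O)OC)CC2=C1CC[C@@H]2C | intermediate
13 | methyl (3S,3aS)-8-{[dimethyl(phenyl)silyl]oxy}-3-methyl-6-[(triisopropylsilyl)oxy]-1,2,3,3a,4,7-hexahydroazulene-5-carboxylate | C[Si](C)(OC1=C2CC[C@H](C)[C@@H]2CC(C(=O)OC)=C(O[Si](C(C)C)(C(C)C)C(C)C)C1)c1ccccc1 | intermediate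
14 | methyl (3S,3aS)-3-methyl-6-[(triisopropylsilyl)oxy]-8-{[(trifluoromethyl)sulfonyl]oxy}-1,2,3,3a,4,7-hexahydroazulene-5-carboxylate | O=S(=O)(OC1=C2CC[C@H](C)[C@@H]2CC(C(=O)OC)=C(O[Si](C(C)C)(C(C)C)C(C)C)C1)C(F)(F)F | intermediate
15 | methyl (3S,3aS)-3,8-dimethyl-6-[(triisopropylsilyl)oxy]-1,2,3,3a,4,7-hexahydroazulene-5-carboxylate | CC1=C2CC[C@H](C)[C@@H]2CC(C(=O)OC)=C(O[Si](C(C)C)(C(C)C)C(C)C)C1 | intermediate
16 | methyl (3S,3aS)-3,8-dimethyl-6-oxo-1,2,3,3a,4,5,6,7-octahydroazulene-5-carboxylate | CC1=C2CC[C@H](C)[C@@H]2CC(C(=O)OC)C(=O)C1 | intermediate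
17 | methyl (3S,3aS,5S,6S)-6-hydroxy-3,8-dimethyl-1,2,3,3a,4,5,6,7-octahydroazulene-5-carboxylate | CC1=C2CC[C@H](C)[C@@H]2C[C@H](C(=O)OC)[C@@H](O)C1 | intermediate
18 | 1-[(3S,3aS,5S,6S)-6-hydroxy-3,8-dimethyl-1,2,3,3a,4,5,6,7-octahydroazulen-5-yl]ethan-1-one (present as its magnesium alkoxide) | CC1=C2CC[C@H](C)[C@@H]2C[C@H](C(C)=O)[C@@H](O)C1 | intermediate
19 | (3S,3aS,5S,6S)-5-(2-hydroxypropan-2-yl)-3,8-dimethyl-1,2,3,3a,4,5,6,7-octahydroazulen-6-ol | CC1=C2CC[C@H](C)[C@@H]2C[C@H](C(C)(C)O)[C@@H](O)C1 | intermediate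
20 | (2E)-3-(4-acetoxyphenyl)prop-2-enoic acid | CC(=O)Oc1ccc(/C=C/C(=O)O)cc1 | starting material
21 | (3S,3aS,5S,6S)-5-(2-hydroxypropan-2-yl)-3,8-dimethyl-1,2,3,3a,4,5,6,7-octahydroazulen-6-yl (2E)-3-(4-acetoxyphenyl)prop-2-enoate | CC1=C2CC[C@H](C)[C@@H]2C[C@H](C(C)(C)O)[C@@H](OC(=O)/C=C/c2ccc(OC(C)=O)cc2)C1 | intermediate
22 | (3S,3aS,5S,6S)-5-(2-hydroxypropan-2-yl)-3,8-dimethyl-1,2,3,3a,4,5,6,7-octahydroazulen-6-yl (2E)-3-(4-hydroxyphenyl)prop-2-enoate | CC1=C2CC[C@H](C)[C@@H]2C[C@H](C(C)(C)O)[C@@H](OC(=O)/C=C/c2ccc(O)cc2)C1 | target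

**Totals**
Total step count: 13. Longest linear sequence: 11 steps (steps 1, 2, 3, 6, 7, 8, 9, 10, 11, 12, 13).

**Steps most likely to fail**

Step 6. The carbenoid addition may be diverted by capture of a ring-opened zwitterion in a five-membered ring closure, by hydrolysis of the ketene acetal before carbene transfer, or by a cyclopropane that does not rearrange. The fallback makes the same two bonds stepwise by ionic chemistry and sets out from 6 and 7. Bromination of 6 with N-bromosuccinimide (THF, −78 °C) at the γ-carbon should give methyl (3S)-2-(bromomethyl)-3-methylcyclopent-1-ene-1-carboxylate F1. C-Alkylation of the sodium enolate of 7 (NaH, THF, 0 °C) with F1 should give methyl 2-{[(5S)-2-(methoxycarbonyl)-5-methylcyclopent-1-en-1-yl]methyl}-3-oxobutanoate F2. Silylation (iPr3SiOTf, Et3N, CH2Cl2) should give methyl 2-{[(5S)-2-(methoxycarbonyl)-5-methylcyclopent-1-en-1-yl]methyl}-3-[(triisopropylsilyl)oxy]but-2-enoate F3. γ-Deprotonation of F3 (LiN(iPr)2, THF, −78 → 0 °C) and intramolecular vinylogous Claisen (Dieckmann-type) condensation onto the ring ester should close ring B and come back to the route at 12.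

Step 7. Hydrometalation of the tetrasubstituted enone may be sluggish, 1,2-reduction or poor facial selectivity may compete, and fluoride may attack the triisopropylsilyl enol ether during triflation.

Step 10. The C8=C8a alkene may migrate into conjugation with the ketone under the hydrogenation conditions, or substrate and catalyst control may be mismatched and erode the diastereoselectivity. The fallback sets C5 and C6 by hydroboration and sets out from 16. Enol triflation (NaH, PhNTf2, THF) should give methyl (3S,3aS)-3,8-dimethyl-6-{[(trifluoromethyl)sulfonyl]oxy}-1,2,3,3a,4,7-hexahydroazulene-5-carboxylate F4. Palladium-catalysed reduction (Pd(OAc)2, PPh3, HCO2H, Et3N, DMF) should give methyl (3S,3aS)-3,8-dimethyl-1,2,3,3a,4,7-hexahydroazulene-5-carboxylate F5. MeMgBr should convert F5 into 2-[(3S,3aS)-3,8-dimethyl-1,2,3,3a,4,7-hexahydroazulen-5-yl]propan-2-ol F6. Asymmetric hydroboration of the trisubstituted C5=C6 alkene of F6 with monoisopinocampheylborane (enantiomer matched to the 5S,6S product), then NaOH/H2O2, should place boron at C6 and hydrogen at C5 by syn addition, giving the trans diol and coming back to the route at 19.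

**Further compounds**
F1 | step 6 | methyl (3S)-2-(bromomethyl)-3-methylcyclopent-1-ene-1-carboxylate | COC(=O)C1=C(CBr)[C@@H](C)CC1
F2 | step 6 | methyl 2-{[(5S)-2-(methoxycarbonyl)-5-methylcyclopent-1-en-1-yl]methyl}-3-oxobutanoate | COC(=O)C1=C(CC(C(C)=O)C(=O)OC)[C@@H](C)CC1
F3 | step 6 | methyl 2-{[(5S)-2-(methoxycarbonyl)-5-methylcyclopent-1-en-1-yl]methyl}-3-[(triisopropylsilyl)oxy]but-2-enoate | COC(=O)C1=C(CC(C(=O)OC)=C(C)O[Si](C(C)C)(C(C)C)C(C)C)[C@@H](C)CC1
F4 | step 10 | methyl (3S,3aS)-3,8-dimethyl-6-{[(trifluoromethyl)sulfonyl]oxy}-1,2,3,3a,4,7-hexahydroazulene-5-carboxylate | CC1=C2CC[C@H](C)[C@@H]2CC(C(=O)OC)=C(OS(=O)(=O)C(F)(F)F)C1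
F5 | step 10 | methyl (3S,3aS)-3,8-dimethyl-1,2,3,3a,4,7-hexahydroazulene-5-carboxylate | CC1=C2CC[C@H](C)[C@@H]2CC(C(=O)OC)=CC1
F6 | step 10 | 2-[(3S,3aS)-3,8-dimethyl-1,2,3,3a,4,7-hexahydroazulen-5-yl]propan-2-ol | CC1=C2CC[C@H](C)[C@@H]2CC(C(C)(C)O)=CC1
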